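The cyclopentane (C1 aryl/methyl, C2 CH–CH3, C3 =CHBr, C4, C5) is disconnected at C2–C3. In the precursor the phenol oxygen of the arene and the carbon that becomes the C2 methyl group are tied as a six-membered lactone, a 4,4-disubstituted chroman-2-one with a bromoalkyne chain on the quaternary carbon. Gold-catalysed 5-exo-dig cyclisation of its silyl ketene acetal closes the cyclopentane, sets C2 through the forced cis ring fusion (aryl and C2 methyl carbon syn on C1–C2) and gives the (Z)-bromomethylene by anti addition to the alkyne. C1 comes from a copper-catalysed asymmetric allylic alkylation; the lactone carbonyl is finally reduced to CH3, releasing the phenol.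

Key step: step 9

Assumption: the sense of induction in step 5 is not predicted here; the ligand enantiomer that delivers the (R) centre from the (Z)-phosphate is to be used, and the (S) form is written only as a placeholder.

Step 1
Reactants: 1 4,7-dimethyl-2H-chromen-2-one (4,7-dimethylcoumarin)
Product: 2 (Z)-3-(2-hydroxy-4-methylphenyl)but-2-en-1-ol
Conditions: i-Bu2AlH (4 equiv), CH2Cl2, −78 → 0 °C; aq. KNaC4H4O6 work-up
Reagents that add atoms: none
Why: Excess i-Bu2AlH reduces the lactone carbonyl twice (hydride reduction of a lactone to a diol) without touching the C3=C4 bond, so the cis geometry held by the coumarin ring is carried into the (Z)-allylic alcohol.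

Step 2
Reactants: 2 (Z)-3-(2-hydroxy-4-methylphenyl)but-2-en-1-ol
Product: 3 (Z)-3-[2-(methoxymethoxy)-4-methylphenyl]but-2-en-1-ol
Conditions: NaH (1.0 equiv), THF, 0 °C; MeOCH2Cl (1.0 equiv), 0 °C
Reagents that add atoms: chloromethyl methyl ether, COCCl
Why: One equivalent of NaH deprotonates only the far more acidic phenol and the phenoxide is alkylated (Williamson-type O-alkylation), so the allylic alcohol can later be activated without closing to the 2H-chromene.

Step 3
Reactants: 3 (Z)-3-[2-(methoxymethoxy)-4-methylphenyl]but-2-en-1-ol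
Product: 4 diethyl (Z)-3-[2-(methoxymethoxy)-4-methylphenyl]but-2-en-1-yl phosphate
Conditions: ClP(O)(OEt)2, Et3N, 4-(dimethylamino)pyridine (cat.), CH2Cl2, 0 °C; used without storage
Reagents that add atoms: diethyl chlorophosphate, CCOP(=O)(Cl)OCC
Why: Phosphorylation of the primary allylic alcohol gives the allylic phosphate, the usual leaving group for copper-catalysed SN2' allylic substitution.

Step 4
Reactants: 5 (4-bromobut-1-yn-1-yl)trimethylsilane
Product: 6 [4-(trimethylsilyl)but-3-yn-1-yl]magnesium bromide (ethereal solution, titrated and used directly)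
Conditions: Mg turnings (1.5 equiv, activated with 1,2-dibromoethane), Et2O, gentle reflux → rt
Reagents that add atoms: magnesium, [Mg]
Why: Magnesium inserts into the primary C–Br bond (Grignard formation) while the silyl-capped alkyne is inert, giving one alkylmagnesium reagent per molecule of bromide for direct use in the allylic alkylation.

Step 5
Reactants: 4 diethyl (Z)-3-[2-(methoxymethoxy)-4-methylphenyl]but-2-en-1-yl phosphate; 6 [4-(trimethylsilyl)but-3-yn-1-yl]magnesium bromide
Product: 7 [(5R)-5-[2-(methoxymethoxy)-4-methylphenyl]-5-methylhept-6-en-1-yn-1-yl]trimethylsilane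
Conditions: Cu(OTf)2 (2 mol %), 1-[(2S)-1-hydroxy-4-methylpentan-2-yl]-3-(2,4,6-trimethylphenyl)-4,5-dihydro-1H-imidazol-3-ium hexafluorophosphate (3 mol %), 6 (1.5 equiv, slow addition), Et2O/CH2Cl2, −30 → −15 °C; aq. NH4Cl work-up
Reagents that add atoms: none
Why: Copper-catalysed enantioselective allylic alkylation of an allylic phosphate with a Grignard reagent (SN2'-selective, the chiral alkoxide-tethered NHC–copper alkyl adding at the disubstituted γ-carbon anti to the phosphate) should create the all-carbon quaternary centre C1 with aryl, methyl, vinyl and homopropargyl groups, its (R) configuration being set by the ligand enantiomer.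

Step 6
Reactants: 7 [(5R)-5-[2-(methoxymethoxy)-4-methylphenyl]-5-methylhept-6-en-1-yn-1-yl]trimethylsilane
Product: 8 (3R)-3-[2-(methoxymethoxy)-4-methylphenyl]-3-methyl-7-(trimethylsilyl)hept-6-yn-1-ol
Conditions: 9-borabicyclo[3.3.1]nonane (1.3 equiv), THF, 0 °C → rt; then H2O2, aq. NaOAc, 0 °C → rt
Reagents that add atoms: hydrogen peroxide, OO
Why: Anti-Markovnikov hydroboration–oxidation of the only terminal alkene with the bulky borane (the silylalkyne reacts much more slowly) should give the primary alcohol without touching the quaternary centre.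

Step 7
Reactants: 8 (3R)-3-[2-(methoxymethoxy)-4-methylphenyl]-3-methyl-7-(trimethylsilyl)hept-6-yn-1-ol
Product: 10 (4R)-4,7-dimethyl-4-[4-(trimethylsilyl)but-3-yn-1-yl]-3,4-dihydro-2H-chromen-2-one, via carboxylic acid 9 (not isolated)
Conditions: 2,2,6,6-tetramethylpiperidin-1-oxyl (20 mol %), PhI(OAc)2 (2.2 equiv), MeCN/H2O 1:1, rt; then 2 M HCl, THF, 50 °C
Reagents that add atoms: water, O
Why: Oxoammonium oxidation takes the primary alcohol through the aldehyde hydrate to the acid, and aqueous acid then removes the methoxymethyl acetal and closes the phenol onto the acid (acid-catalysed lactonisation favoured by the gem-disubstituted carbon), tying the phenol oxygen to the future C2 methyl carbon.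

Step 8
Reactants: 10 (4R)-4,7-dimethyl-4-[4-(trimethylsilyl)but-3-yn-1-yl]-3,4-dihydro-2H-chromen-2-one
Product: 11 (4R)-4-(4-bromobut-3-yn-1-yl)-4,7-dimethyl-3,4-dihydro-2H-chromen-2-one
Conditions: N-bromosuccinimide (1.2 equiv), AgNO3 (10 mol %), acetone, rt, dark
Reagents that add atoms: N-bromosuccinimide, O=C1CCC(=O)N1Br
Why: Silver-catalysed bromodesilylation of the alkynylsilane (via a silver acetylide) should exchange SiMe3 for Br directly under neutral conditions that leave the lactone and the arene alone.

Step 9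
Reactants: 11 (4R)-4-(4-bromobut-3-yn-1-yl)-4,7-dimethyl-3,4-dihydro-2H-chromen-2-one
Product: 13 (3Z,3aR,9bR)-3-(bromomethylidene)-7,9b-dimethyl-1,2,3,3a-tetrahydrocyclopenta[c]chromen-4(9bH)-one (cis-fused tricyclic lactone), via silyl ketene acetal 12 (not isolated)
Conditions: KN(SiMe3)2 (1.1 equiv), t-BuMe2SiCl (1.3 equiv, present from the start), THF, −78 °C; solvent exchange; Ph3PAuCl (5 mol %), AgBF4 (5 mol %), CH2Cl2/MeOH 10:1, 0 °C → rt
Reagents that add atoms: none
Why: O-Silylation of the potassium enolate gives the cyclic silyl ketene acetal 12, whose nucleophilic carbon attacks the bromoalkyne activated by cationic monovalent gold (Ph3PAu+) anti to the metal, after which methanol removes the silyl group and protodeaurates the alkenylgold with retention. The closest known reaction type is the gold-catalysed carbocyclisation of silyl enol ethers and silyl ketene aminals onto alkynes, 1-haloalkynes included (Conia-ene manifold). The cyclopentane is closed in the 5-exo-dig mode by attack on the internal alkyne carbon. The new stereocentre C2 is controlled by the existing quaternary centre C1 through the ring: the two-carbon tether on C1 can reach only the face of the planar ketene acetal carbon on which it sits, so the ring fusion is cis and the lactone carbonyl (the future C2 methyl) is syn to the aryl ring. Anti addition across the alkyne places Br on the same side as the new C2–C3 bond, which is the (Z)-bromomethylene. The step needs 5-exo over 6-endo closure and direct attack instead of 1,2-bromine migration, which the short tether on a quaternary carbon (Thorpe–Ingold effect) and the strongly nucleophilic ketene acetal with a phosphine-ligated cationic gold catalyst should secure.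

Step 10
Reactants: 13 (3Z,3aR,9bR)-3-(bromomethylidene)-7,9b-dimethyl-1,2,3,3a-tetrahydrocyclopenta[c]chromen-4(9bH)-one
Product: 14 (3Z,3aR,9bR)-3-(bromomethylidene)-7,9b-dimethyl-1,2,3,3a,4,9b-hexahydrocyclopenta[c]chromen-4-ol (lactol, mixture at C4)
Conditions: i-Bu2AlH (1.1 equiv), CH2Cl2, −78 °C
Reagents that add atoms: none
Why: One equivalent of i-Bu2AlH at low temperature stops at the lactol through a stable tetrahedral aluminate (partial lactone reduction), the new lactol carbon forming as an anomeric mixture that is destroyed in the next step.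

Step 11
Reactants: 14 (3Z,3aR,9bR)-3-(bromomethylidene)-7,9b-dimethyl-1,2,3,3a,4,9b-hexahydrocyclopenta[c]chromen-4-ol
Product: 16 2-[(1R,2R,3Z)-3-(bromomethylidene)-1,2-dimethylcyclopentyl]-5-methylphenol, via tosylhydrazone 15 (not isolated)
Conditions: TsNHNH2 (1.1 equiv), EtOH, rt; then catecholborane (3 equiv), CHCl3, 0 °C; NaOAc·3H2O, 60 °C
Reagents that add atoms: none
Why: The lactol opens to the hydroxy aldehyde, which condenses with tosylhydrazide, and hydroboration of the C=N bond followed by acetate-induced loss of sulfinate and N2 (Caglioti-type tosylhydrazone reduction) turns the former lactone carbon into the C2 methyl group under mild conditions that should not epimerise C2.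

Step 12
Reactants: 16 2-[(1R,2R,3Z)-3-(bromomethylidene)-1,2-dimethylcyclopentyl]-5-methylphenol
Product: 17 4-bromo-2-[(1R,2R,3Z)-3-(bromomethylidene)-1,2-dimethylcyclopentyl]-5-methylphenol
Conditions: N-bromosuccinimide (1.0 equiv), MeCN, −20 → 0 °C
Reagents that add atoms: N-bromosuccinimide, O=C1CCC(=O)N1Br
Why: Electrophilic aromatic bromination should occur para to the phenol OH (ortho to the ring methyl), the most activated open position, while the electron-poor bromoalkene stays untouched.

Compound list
1 | 4,7-dimethyl-2H-chromen-2-one | Cc1ccc2c(c1)oc(=O)cc2C | starting material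
2 | (Z)-3-(2-hydroxy-4-methylphenyl)but-2-en-1-ol | Cc1ccc(/C(C)=C\CO)c(O)c1 | intermediate
3 | (Z)-3-[2-(methoxymethoxy)-4-methylphenyl]but-2-en-1-ol | Cc1ccc(/C(C)=C\CO)c(OCOC)c1 | intermediate
4 | diethyl (Z)-3-[2-(methoxymethoxy)-4-methylphenyl]but-2-en-1-yl phosphate | Cc1ccc(/C(C)=C\COP(=O)(OCC)OCC)c(OCOC)c1 | intermediate
5 | (4-bromobut-1-yn-1-yl)trimethylsilane | C[Si](C)(C)C#CCCBr | starting material
6 | [4-(trimethylsilyl)but-3-yn-1-yl]magnesium bromide | C[Si](C)(C)C#CCC[Mg]Br | intermediate
7 | [(5R)-5-[2-(methoxymethoxy)-4-methylphenyl]-5-methylhept-6-en-1-yn-1-yl]trimethylsilane | Cc1ccc([C@](C=C)(C)CCC#C[Si](C)(C)C)c(OCOC)c1 | intermediate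
8 | (3R)-3-[2-(methoxymethoxy)-4-methylphenyl]-3-methyl-7-(trimethylsilyl)hept-6-yn-1-ol | Cc1ccc([C@](CCO)(C)CCC#C[Si](C)(C)C)c(OCOC)c1 | intermediate
9 | (3R)-3-[2-(methoxymethoxy)-4-methylphenyl]-3-methyl-7-(trimethylsilyl)hept-6-ynoic acid | Cc1ccc([C@](CC(=O)O)(C)CCC#C[Si](C)(C)C)c(OCOC)c1 | intermediate (not isolated)
10 | (4R)-4,7-dimethyl-4-[4-(trimethylsilyl)but-3-yn-1-yl]-3,4-dihydro-2H-chromen-2-one | Cc1ccc2c(c1)OC(=O)C[C@@]2(C)CCC#C[Si](C)(C)C | intermediate
11 | (4R)-4-(4-bromobut-3-yn-1-yl)-4,7-dimethyl-3,4-dihydro-2H-chromen-2-one | Cc1ccc2c(c1)OC(=O)C[C@@]2(C)CCC#CBr | intermediate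
12 | {[(4R)-4-(4-bromobut-3-yn-1-yl)-4,7-dimethyl-4H-chromen-2-yl]oxy}(tert-butyl)dimethylsilane | Cc1ccc2c(c1)OC(O[Si](C)(C)C(C)(C)C)=C[C@@]2(C)CCC#CBr | intermediate (not isolated)
13 | (3Z,3aR,9bR)-3-(bromomethylidene)-7,9b-dimethyl-1,2,3,3a-tetrahydrocyclopenta[c]chromen-4(9bH)-one, cis-fused | Cc1ccc2c(c1)OC(=O)[C@H]1/C(=C\Br)CC[C@@]21C | intermediate
14 | (3Z,3aR,9bR)-3-(bromomethylidene)-7,9b-dimethyl-1,2,3,3a,4,9b-hexahydrocyclopenta[c]chromen-4-ol, mixture at the lactol carbon | Cc1ccc2c(c1)OC(O)[C@H]1/C(=C\Br)CC[C@@]21C | intermediate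
15 | 4-methyl-N'-{[(1R,2R,5Z)-5-(bromomethylidene)-2-(2-hydroxy-4-methylphenyl)-2-methylcyclopentyl]methylidene}benzenesulfonohydrazide | Cc1ccc([C@]2(C)CC/C(=C/Br)[C@@H]2C=NNS(=O)(=O)c2ccc(C)cc2)c(O)c1 | intermediate (not isolated)
16 | 2-[(1R,2R,3Z)-3-(bromomethylidene)-1,2-dimethylcyclopentyl]-5-methylphenol | Cc1ccc([C@]2(C)CC/C(=C/Br)[C@@H]2C)c(O)c1 | intermediate
17 | 4-bromo-2-[(1R,2R,3Z)-3-(bromomethylidene)-1,2-dimethylcyclopentyl]-5-methylphenol | Cc1cc(O)c([C@]2(C)CC/C(=C/Br)[C@@H]2C)cc1Br | target

Total step count: 12 (11 on the main line and 1 for the Grignard reagent). Longest linear sequence: 11 steps (1 → 2 → 3 → 4 → 7 → 8 → 10 → 11 → 13 → 14 → 16 → 17).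

Steps most likely to fail

Step 9. The silyl ketene acetal may be protodesilylated by methanol before the C–C bond forms, or the gold-activated bromoalkyne may close 6-endo or undergo 1,2-bromine migration. The fallback replaces the silyl ketene acetal by a 1,3-dicarbonyl donor and sets out from 11. Acylation of its lithium enolate (LiN(SiMe3)2, THF, −78 °C) with di-tert-butyl dicarbonate should give tert-butyl (4R)-4-(4-bromobut-3-yn-1-yl)-4,7-dimethyl-2-oxochromane-3-carboxylate F1, a cyclic malonate whose enol is the classical Conia-ene donor. Ph3PAuCl/AgOTf in CH2Cl2 should then close the cyclopentane to tert-butyl (3Z,3aR,9bS)-3-(bromomethylidene)-7,9b-dimethyl-4-oxo-1,2,3,9b-tetrahydrocyclopenta[c]chromene-3a(4H)-carboxylate F2, with the lactone carbonyl syn and the ester anti to the aryl ring. CF3CO2H followed by warming in toluene removes the tert-butyl group and decarboxylates; protonation of the lactone enol on the convex face comes back to the route at 13.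

Step 5. Enantioselectivity may erode and SN2 product may leak with the (Z)-configured, ortho-alkoxyaryl phosphate, and the Grignard reagent may react through an uncatalysed background pathway or attack the phosphate at phosphorus. The fallback forms the other C–C bond of the quaternary centre (C1–CH3 instead of C1–C5) and sets out from 1. Deprotonation at the 4-methyl group (LiN(SiMe3)2, THF, −78 °C) and alkylation of the extended enolate with 3-bromo-1-(trimethylsilyl)prop-1-yne should give 7-methyl-4-[4-(trimethylsilyl)but-3-yn-1-yl]-2H-chromen-2-one F3. The operations of steps 1 to 3 then give (Z)-3-(2-hydroxy-4-methylphenyl)-7-(trimethylsilyl)hept-2-en-6-yn-1-ol F4, its methoxymethyl ether (Z)-3-[2-(methoxymethoxy)-4-methylphenyl]-7-(trimethylsilyl)hept-2-en-6-yn-1-ol F5 and the phosphate diethyl (Z)-3-[2-(methoxymethoxy)-4-methylphenyl]-7-(trimethylsilyl)hept-2-en-6-yn-1-yl phosphate F6. Copper-catalysed asymmetric allylic substitution with the small, reactive methyl nucleophile (MeMgBr or Me2Zn, chiral NHC–copper catalyst) comes back to the route at 7.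

Step 11. Hydrazone formation from the hindered lactol may be incomplete, and C2 may epimerise through the open-chain aldehyde or hydrazone. The fallback avoids any carbonyl-level intermediate and sets out from 13. LiAlH4 (THF, 0 °C) opens the lactone to 2-[(1R,2R,3Z)-3-(bromomethylidene)-2-(hydroxymethyl)-1-methylcyclopentyl]-5-methylphenol F7. MsCl/Et3N gives the bis-mesylate [(1R,2R,5Z)-5-(bromomethylidene)-2-{2-[(methylsulfonyl)oxy]-4-methylphenyl}-2-methylcyclopentyl]methyl methanesulfonate F8. LiEt3BH (THF, 0 °C → rt) displaces the primary mesylate by hydride to give 2-[(1R,2R,3Z)-3-(bromomethylidene)-1,2-dimethylcyclopentyl]-5-methylphenyl methanesulfonate F9, and KOH/MeOH frees the phenol, coming back to the route at 16.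

Further compounds
F1 | step 9 | tert-butyl (4R)-4-(4-bromobut-3-yn-1-yl)-4,7-dimethyl-2-oxochromane-3-carboxylate (mixture at C3) | Cc1ccc2c(c1)OC(=O)C(C(=O)OC(C)(C)C)[C@@]2(C)CCC#CBr
F2 | step 9 | tert-butyl (3Z,3aR,9bS)-3-(bromomethylidene)-7,9b-dimethyl-4-oxo-1,2,3,9b-tetrahydrocyclopenta[c]chromene-3a(4H)-carboxylate | Cc1ccc2c(c1)OC(=O)[C@@]1(C(=O)OC(C)(C)C)/C(=C\Br)CC[C@@]21C
F3 | step 5 | 7-methyl-4-[4-(trimethylsilyl)but-3-yn-1-yl]-2H-chromen-2-one | Cc1ccc2c(c1)oc(=O)cc2CCC#C[Si](C)(C)C
F4 | step 5 | (Z)-3-(2-hydroxy-4-methylphenyl)-7-(trimethylsilyl)hept-2-en-6-yn-1-ol | Cc1ccc(/C(CCC#C[Si](C)(C)C)=C\CO)c(O)c1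
F5 | step 5 | (Z)-3-[2-(methoxymethoxy)-4-methylphenyl]-7-(trimethylsilyl)hept-2-en-6-yn-1-ol | Cc1ccc(/C(CCC#C[Si](C)(C)C)=C\CO)c(OCOC)c1
F6 | step 5 | diethyl (Z)-3-[2-(methoxymethoxy)-4-methylphenyl]-7-(trimethylsilyl)hept-2-en-6-yn-1-yl phosphate | Cc1ccc(/C(CCC#C[Si](C)(C)C)=C\COP(=O)(OCC)OCC)c(OCOC)c1
F7 | step 11 | 2-[(1R,2R,3Z)-3-(bromomethylidene)-2-(hydroxymethyl)-1-methylcyclopentyl]-5-methylphenol | Cc1ccc([C@]2(C)CC/C(=C/Br)[C@@H]2CO)c(O)c1
F8 | step 11 | [(1R,2R,5Z)-5-(bromomethylidene)-2-{2-[(methylsulfonyl)oxy]-4-methylphenyl}-2-methylcyclopentyl]methyl methanesulfonate | Cc1ccc([C@]2(C)CC/C(=C/Br)[C@@H]2COS(C)(=O)=O)c(OS(C)(=O)=O)c1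
F9 | step 11 | 2-[(1R,2R,3Z)-3-(bromomethylidene)-1,2-dimethylcyclopentyl]-5-methylphenyl methanesulfonate | Cc1ccc([C@]2(C)CC/C(=C/Br)[C@@H]2C)c(OS(C)(=O)=O)c1
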